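**Retrosynthetic overview**

1. Locants follow the 1,7-dioxaspiro[4.4]nonane target: ring A = O1–C2(=O)–C3–C4–C5, ring B = C5–C6(=O)–O7–C8–C9. The strategy rests on ring B: its methylene C9 lies between the carbinol C8 (O7, decenyl chain) and the spiro carbon C5, so O7–C8 and C5–C9 are the β- and α-bonds of a nitroalkene C9=C8, while C6 and C5 are the carboxyl and keto carbons of an α-keto acid whose ketone oxygen becomes O1 of ring A.
2. Key disconnection: nitro bis-lactone 15 ⇒ α-keto acid 8 + nitroalkene 12 (carboxylate oxa-Michael, nitronate Henry, lactonisation of the new C5 alkoxide on the C2 methyl ester); ring B forms first and ring A second in one flask, and the C9 nitro group is then removed.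
3. 8 ⇐ tert-butyl acetate + dibenzyl oxalate (Claisen), methyl bromoacetate (alkylation), catalytic asymmetric α-hydroxylation (sets C4), silylation, hydrogenolysis; the three esters are differentiated (benzyl → acid for the key step, methyl → acyl donor for ring A, tert-butyl → the final C4 acid).
4. 12 ⇐ undec-10-enal + nitromethane (Henry reaction, dehydration).
5. End game: radical denitration, desilylation, hydroxylation at C3 trans to the C4 alkoxide, acidolysis of the tert-butyl ester.

Key step: step 8

Assumption: the sense of induction of the nickel-catalysed hydroxylation (step 3) on this oxalyl succinate cannot be assigned in advance, so the ligand antipode is fixed after the first run to give (R)-6.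

**Route**

Step 1
Reactants: 1 tert-butyl acetate; 2 dibenzyl oxalate
Product: 3 1-benzyl 4-tert-butyl 2-oxobutanedioate
Conditions: LiN(iPr)2 (LDA, 2.1 equiv), 1 (2.1 equiv), THF, −78 °C; then 2 (1.0 equiv), −78 → −20 °C; aq. HCl
Reagents that add atoms: none
Why: Crossed Claisen condensation, in which the lithium enolate of the tert-butyl ester attacks the highly electrophilic oxalate once and the second equivalent of enolate removes the acidic methylene proton of the product, which protects it from further addition.

Step 2
Reactants: 3 1-benzyl 4-tert-butyl 2-oxobutanedioate; 4 methyl bromoacetate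
Product: 5 1-benzyl 2-tert-butyl 3-methyl 1-oxopropane-1,2,3-tricarboxylate (racemic)
Conditions: K2CO3 (1.05 equiv), 4 (0.95 equiv), acetone, 0 °C → rt
Reagents that add atoms: none
Why: SN2 C-alkylation of the stabilised 1,3-dicarbonyl enolate with a soft α-halo ester; one equivalent of mild base and a slight deficit of the bromide hold back a second alkylation.

Step 3
Reactants: 5 1-benzyl 2-tert-butyl 3-methyl 1-oxopropane-1,2,3-tricarboxylate
Product: 6 1-benzyl 2-tert-butyl 3-methyl (2R)-2-hydroxy-1-oxopropane-1,2,3-tricarboxylate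
Conditions: Ni(ClO4)2·6H2O (10 mol %), 4,6-bis(4-phenyl-4,5-dihydro-1,3-oxazol-2-yl)dibenzofuran (11 mol %, the antipode that gives (R)-6), racemic 2-(phenylsulfonyl)-3-phenyloxaziridine (1.2 equiv), 4 Å MS, CH2Cl2, rt
Reagents that add atoms: 2-(phenylsulfonyl)-3-phenyloxaziridine, O=S(=O)(c1ccccc1)N1OC1c1ccccc1
Why: Catalytic enantioselective electrophilic α-hydroxylation of an α-substituted β-keto ester: 5 should bind divalent nickel as a two-point enolate through the ketone and the bulky tert-butyl ester carbonyl, the bis(oxazoline) blocks one enolate face and the oxaziridine delivers oxygen to the other, which sets the quaternary carbinol centre (later C4).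

Step 4
Reactants: 6 1-benzyl 2-tert-butyl 3-methyl (2R)-2-hydroxy-1-oxopropane-1,2,3-tricarboxylate
Product: 7 1-benzyl 2-tert-butyl 3-methyl (2R)-1-oxo-2-(triethylsilyloxy)propane-1,2,3-tricarboxylate
Conditions: Et3SiOTf (1.5 equiv), 2,6-lutidine (2.0 equiv), CH2Cl2, −78 → 0 °C
Reagents that add atoms: triethylsilyl trifluoromethanesulfonate, CC[Si](CC)(CC)OS(=O)(=O)C(F)(F)F
Why: Silylation of a hindered tertiary alcohol with a silyl triflate and a non-nucleophilic base; the neighbouring ketone is non-enolisable, so no enol silane can form.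

Step 5
Reactants: 7 1-benzyl 2-tert-butyl 3-methyl (2R)-1-oxo-2-(triethylsilyloxy)propane-1,2,3-tricarboxylate
Product: 8 (3R)-3-(tert-butoxycarbonyl)-5-methoxy-2,5-dioxo-3-(triethylsilyloxy)pentanoic acid
Conditions: H2 (1 atm), Pd/C (10 wt % palladium on carbon), EtOAc, rt; filtered, concentrated cold and used at once
Reagents that add atoms: none
Why: Hydrogenolysis of the benzyl ester under neutral conditions frees only the α-keto acid, while the methyl and tert-butyl esters, the silyl ether and the ketone (slow to reduce over palladium) should remain.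

Step 6
Reactants: 9 undec-10-enal; 10 nitromethane
Product: 11 1-nitrododec-11-en-2-ol (racemic)
Conditions: 10 (5 equiv), KOtBu (5 mol %), THF/tBuOH (1:1), 0 °C → rt; AcOH
Reagents that add atoms: none
Why: Base-catalysed Henry (nitroaldol) addition of nitromethane to an unhindered aliphatic aldehyde; the carbinol centre is racemic and is destroyed in the next step.

Step 7
Reactants: 11 1-nitrododec-11-en-2-ol
Product: 12 (E)-1-nitrododeca-1,11-diene
Conditions: MsCl (1.2 equiv), Et3N (2.5 equiv), CH2Cl2, −20 → 0 °C
Reagents that add atoms: none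
Why: Mesylation of the β-nitro alcohol followed by E1cB elimination gives the conjugated nitroalkene, the E isomer being thermodynamically preferred.

Step 8
Reactants: 8 (3R)-3-(tert-butoxycarbonyl)-5-methoxy-2,5-dioxo-3-(triethylsilyloxy)pentanoic acid; 12 (E)-1-nitrododeca-1,11-diene
Product: 15 tert-butyl (4R,5S,8R,9R)-8-(dec-9-en-1-yl)-9-nitro-2,6-dioxo-4-(triethylsilyloxy)-1,7-dioxaspiro[4.4]nonane-4-carboxylate, via oxa-Michael adduct 13 (not isolated), via nitroaldol adduct 14 (not isolated)
Conditions: 12 (1.3 equiv), 2,6-lutidine (1.1 equiv), N,N'-bis[3,5-bis(trifluoromethyl)phenyl]thiourea (0.2 equiv), 4 Å MS, CH2Cl2 (0.2 M), 0 °C → rt; aq. citric acid work-up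
Reagents that add atoms: none
Why: Proposed new method: the lutidinium carboxylate of 8 adds through oxygen to the β-carbon of nitroalkene 12 held by the thiourea (reversible oxa-Michael, 13), the nitronate carbon so formed attacks the neighbouring ketone, which is non-enolisable and flanked by two acyl groups (reversible intramolecular Henry, 14), and the tertiary alkoxide is drained by acyl substitution at the methyl ester, the methoxide being reprotonated by lutidinium, a base pair too weak to hold the product as its nitronate, which could otherwise expel either lactone oxygen by E1cB. The closest known reactions are the domino hetero-Michael/Henry annulations of nitroalkenes with mercapto- or hydroxy-carbonyl compounds (tetrahydrothiophenes from mercaptoacetaldehyde, nitrochromenes from salicylaldehydes); a carboxylate donor combined with an α-keto acid acceptor is without precedent. Ring B closes 5-exo-trig at the ketone carbonyl after the intermolecular O7–C8 bond formation, ring A closes 5-exo-trig at the ester carbonyl, and only this last closure is irreversible. C5 should be set by attack of the nitronate anti to the C4 silyloxy group, with the flat tert-butoxycarbonyl group beside the incoming carbon and the CH2CO2Me arm next to the ketone oxygen (polar Felkin–Anh), while C8 and C9 are set under equilibration (retro-oxa-Michael, nitronate epimerisation) so that the nitro group lies trans to both the decenyl chain and the C4 carbon, which leaves chain and C4 cis on ring B. The step needs O-addition of the carboxylate to 12 to win over base-induced deconjugation and oligomerisation of 12 and over addition of the liberated methanol; this is secured because 8 has no enolisable position, is by far the strongest acid present and so keeps the medium buffered, and because its adduct is the only one with an internal irreversible exit.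

Step 9
Reactants: 15 tert-butyl (4R,5S,8R,9R)-8-(dec-9-en-1-yl)-9-nitro-2,6-dioxo-4-(triethylsilyloxy)-1,7-dioxaspiro[4.4]nonane-4-carboxylate
Product: 16 tert-butyl (4R,5S,8R)-8-(dec-9-en-1-yl)-2,6-dioxo-4-(triethylsilyloxy)-1,7-dioxaspiro[4.4]nonane-4-carboxylate
Conditions: Bu3SnH (3 equiv), AIBN (0.3 equiv, in portions), toluene (0.1 M in 15), 100 °C
Reagents that add atoms: none
Why: Radical denitration: the stannyl radical adds to a nitro oxygen, the adduct fragments to the secondary C9 radical (assisted by its two β-acyloxy neighbours) and hydrogen transfer from the tin hydride, kept concentrated so that it outruns a 1,2-acyloxy shift, gives the methylene; C9 ceases to be a stereocentre and C4, C5 and C8 are untouched.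

Step 10
Reactants: 16 tert-butyl (4R,5S,8R)-8-(dec-9-en-1-yl)-2,6-dioxo-4-(triethylsilyloxy)-1,7-dioxaspiro[4.4]nonane-4-carboxylate
Product: 17 tert-butyl (4R,5S,8R)-8-(dec-9-en-1-yl)-4-hydroxy-2,6-dioxo-1,7-dioxaspiro[4.4]nonane-4-carboxylate
Conditions: HF·pyridine, pyridine/THF, 0 °C → rt
Reagents that add atoms: none
Why: Fluoride-driven cleavage of the triethylsilyl ether under buffered, weakly acidic conditions that should leave both lactones, the tert-butyl ester and the alkene intact.

Step 11
Reactants: 17 tert-butyl (4R,5S,8R)-8-(dec-9-en-1-yl)-4-hydroxy-2,6-dioxo-1,7-dioxaspiro[4.4]nonane-4-carboxylate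
Product: 18 tert-butyl (3R,4R,5S,8R)-8-(dec-9-en-1-yl)-3,4-dihydroxy-2,6-dioxo-1,7-dioxaspiro[4.4]nonane-4-carboxylate
Conditions: LiN(SiMe3)2 (2.3 equiv), THF, −78 °C; then 2-(phenylsulfonyl)-3-phenyloxaziridine (1.3 equiv), −78 °C; AcOH at −78 °C
Reagents that add atoms: 2-(phenylsulfonyl)-3-phenyloxaziridine, O=S(=O)(c1ccccc1)N1OC1c1ccccc1
Why: Electrophilic hydroxylation of an alkoxide–enolate dianion (Fráter–Seebach type): the C4 lithium alkoxide forms first and blocks β-elimination, C3 is the only enolisable position, and the oxaziridine should approach the enolate anti to the solvated C4 alkoxide, which places the new C3 hydroxyl trans to the C4 hydroxyl as the target requires.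

Step 12
Reactants: 18 tert-butyl (3R,4R,5S,8R)-8-(dec-9-en-1-yl)-3,4-dihydroxy-2,6-dioxo-1,7-dioxaspiro[4.4]nonane-4-carboxylate
Product: 19 (3R,4R,5S,8R)-8-(dec-9-en-1-yl)-3,4-dihydroxy-2,6-dioxo-1,7-dioxaspiro[4.4]nonane-4-carboxylic acid
Conditions: TFA/CH2Cl2 (1:4), 0 °C → rt, stopped at full conversion
Reagents that add atoms: none
Why: Acidolysis of the tert-butyl ester by alkyl–oxygen cleavage (loss of isobutene) frees the C4 acid without any nucleophile that could open the two γ-lactones, and the dilute cold acid should spare the terminal alkene.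

**Compound list**

1 | tert-butyl acetate | CC(=O)OC(C)(C)C | starting material
2 | dibenzyl oxalate | O=C(OCc1ccccc1)C(=O)OCc1ccccc1 | starting material
3 | 1-benzyl 4-tert-butyl 2-oxobutanedioate | O=C(OCc1ccccc1)C(=O)CC(=O)OC(C)(C)C | intermediate
4 | methyl bromoacetate | COC(=O)CBr | starting material
5 | 1-benzyl 2-tert-butyl 3-methyl 1-oxopropane-1,2,3-tricarboxylate (racemic) | O=C(OCc1ccccc1)C(=O)C(CC(=O)OC)C(=O)OC(C)(C)C | intermediate
6 | 1-benzyl 2-tert-butyl 3-methyl (2R)-2-hydroxy-1-oxopropane-1,2,3-tricarboxylate | O=C(OCc1ccccc1)C(=O)[C@](O)(CC(=O)OC)C(=O)OC(C)(C)C | intermediate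
7 | 1-benzyl 2-tert-butyl 3-methyl (2R)-1-oxo-2-(triethylsilyloxy)propane-1,2,3-tricarboxylate | O=C(OCc1ccccc1)C(=O)[C@](O[Si](CC)(CC)CC)(CC(=O)OC)C(=O)OC(C)(C)C | intermediate
8 | (3R)-3-(tert-butoxycarbonyl)-5-methoxy-2,5-dioxo-3-(triethylsilyloxy)pentanoic acid | OC(=O)C(=O)[C@](O[Si](CC)(CC)CC)(CC(=O)OC)C(=O)OC(C)(C)C | intermediate
9 | undec-10-enal | C=CCCCCCCCCC=O | starting material
10 | nitromethane | C[N+](=O)[O-] | starting material
11 | 1-nitrododec-11-en-2-ol (racemic) | C=CCCCCCCCCC(O)C[N+](=O)[O-] | intermediate
12 | (E)-1-nitrododeca-1,11-diene | C=CCCCCCCCC/C=C/[N+](=O)[O-] | intermediate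
13 | 1-tert-butyl 4-methyl (2R)-2-(2-{[(2R)-1-nitrododec-11-en-2-yl]oxy}-2-oxoacetyl)-2-(triethylsilyloxy)butanedioate (oxa-Michael adduct, drawn in its C-protonated form) | C=CCCCCCCCC[C@H](C[N+](=O)[O-])OC(=O)C(=O)[C@](O[Si](CC)(CC)CC)(CC(=O)OC)C(=O)OC(C)(C)C | intermediate
14 | 1-tert-butyl 4-methyl (2R)-2-[(3S,4R,5R)-5-(dec-9-en-1-yl)-3-hydroxy-4-nitro-2-oxooxolan-3-yl]-2-(triethylsilyloxy)butanedioate (nitroaldol adduct, ring B closed) | C=CCCCCCCCC[C@@H]1[C@@H]([N+](=O)[O-])[C@@](O)(C(=O)O1)[C@](O[Si](CC)(CC)CC)(CC(=O)OC)C(=O)OC(C)(C)C | intermediate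
15 | tert-butyl (4R,5S,8R,9R)-8-(dec-9-en-1-yl)-9-nitro-2,6-dioxo-4-(triethylsilyloxy)-1,7-dioxaspiro[4.4]nonane-4-carboxylate | C=CCCCCCCCC[C@@H]1[C@@H]([N+](=O)[O-])[C@@]2(OC(=O)C[C@]2(O[Si](CC)(CC)CC)C(=O)OC(C)(C)C)C(=O)O1 | intermediate
16 | tert-butyl (4R,5S,8R)-8-(dec-9-en-1-yl)-2,6-dioxo-4-(triethylsilyloxy)-1,7-dioxaspiro[4.4]nonane-4-carboxylate | C=CCCCCCCCC[C@@H]1C[C@@]2(OC(=O)C[C@]2(O[Si](CC)(CC)CC)C(=O)OC(C)(C)C)C(=O)O1 | intermediate
17 | tert-butyl (4R,5S,8R)-8-(dec-9-en-1-yl)-4-hydroxy-2,6-dioxo-1,7-dioxaspiro[4.4]nonane-4-carboxylate | C=CCCCCCCCC[C@@H]1C[C@@]2(OC(=O)C[C@]2(O)C(=O)OC(C)(C)C)C(=O)O1 | intermediate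
18 | tert-butyl (3R,4R,5S,8R)-8-(dec-9-en-1-yl)-3,4-dihydroxy-2,6-dioxo-1,7-dioxaspiro[4.4]nonane-4-carboxylate | C=CCCCCCCCC[C@@H]1C[C@@]2(OC(=O)[C@H](O)[C@]2(O)C(=O)OC(C)(C)C)C(=O)O1 | intermediate
19 | (3R,4R,5S,8R)-8-(dec-9-en-1-yl)-3,4-dihydroxy-2,6-dioxo-1,7-dioxaspiro[4.4]nonane-4-carboxylic acid | C=CCCCCCCCC[C@@H]1C[C@@]2(OC(=O)[C@H](O)[C@]2(O)C(=O)O)C(=O)O1 | target

**Step count**

Total: 12 steps. Longest linear sequence: 10 steps (steps 1–5 and 8–12); steps 6 and 7 form the second branch.

**Steps most likely to fail**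

First, step 8, the domino annulation. The carboxylate may be too weak a donor, so that nitroalkene 12 deconjugates or oligomerises before any adduct is trapped. The Henry closure may also take the wrong face of the ketone, or the C5 alkoxide may pick up the neighbouring silyl group instead of lactonising. The fallback sets out from aldehyde 9 and benzyl keto ester 7 and rejoins the route at 16, so the nitro relay and step 9 are skipped:
- MeMgBr (THF, 0 °C) adds to 9 to give dodec-11-en-2-ol F1, and Dess–Martin periodinane oxidises it to dodec-11-en-2-one F2.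
- The kinetic lithium enolate of F2 (LiN(iPr)2, THF, −78 °C, deprotonation at the methyl group) adds to the ketone of 7. This is an aldol addition to an α-keto ester, expected in the same Felkin–Anh sense. The aldolate lactonises onto the methyl ester to give the ring A keto lactone diester F3.
- NaBH4 (THF/MeOH, −40 °C) reduces only the chain ketone to the hydroxy diester F4.
- Camphorsulfonic acid in toluene at 60 °C closes ring B on the benzyl ester with loss of benzyl alcohol, giving 16 after separation from its C8 epimer.

Second, step 11, the C3 hydroxylation. The oxaziridine may approach the dianion from the alkoxide face, because the tert-butoxycarbonyl group shields the other one, so that the cis-diol predominates. The fallback sets out from 17 and rejoins at 18, and it sets C3 by a reduction instead of a C–O bond formation: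
- The enolate oxidation is run as in step 11 and the product, chiefly or partly the (3S)-epimer F5, is not separated.
- IBX (EtOAc, 70 °C) oxidises the secondary hydroxyl, without glycol cleavage, to the non-enolisable 3-oxo lactone F6.
- Me4N[BH(OAc)3] (MeCN/AcOH, −20 °C) binds the C4 hydroxyl and delivers hydride to the C3 ketone from that face, which should give the trans-diol 18.

Third, step 3, the asymmetric hydroxylation. Uncatalysed oxidation of the strongly enolised oxalyl ester, or binding of nickel through the α-keto ester instead of the β-keto ester unit, would erode the enantiomeric purity of 6. The fallback sets out from 5 and rejoins at 6: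
- 5 is hydroxylated without chiral control (the same oxaziridine, Ni(ClO4)2·6H2O without ligand, CH2Cl2) to the racemic alcohol F7.
- F7 is resolved by preparative supercritical-fluid chromatography on a polysaccharide chiral phase. The (R)-enantiomer is 6, and its configuration is to be confirmed by correlation after step 8.

Further compounds
F1 | step 8 | dodec-11-en-2-ol (racemic) | C=CCCCCCCCCC(C)O
F2 | step 8 | dodec-11-en-2-one | C=CCCCCCCCCC(C)=O
F3 | step 8 | 2-benzyl 3-tert-butyl (2S,3R)-5-oxo-2-(2-oxododec-11-en-1-yl)-3-(triethylsilyloxy)oxolane-2,3-dicarboxylate | C=CCCCCCCCCC(=O)C[C@@]1(OC(=O)C[C@]1(O[Si](CC)(CC)CC)C(=O)OC(C)(C)C)C(=O)OCc1ccccc1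
F4 | step 8 | 2-benzyl 3-tert-butyl (2S,3R)-2-[(2R)-2-hydroxydodec-11-en-1-yl]-5-oxo-3-(triethylsilyloxy)oxolane-2,3-dicarboxylate | C=CCCCCCCCC[C@@H](O)C[C@@]1(OC(=O)C[C@]1(O[Si](CC)(CC)CC)C(=O)OC(C)(C)C)C(=O)OCc1ccccc1
F5 | step 11 | tert-butyl (3S,4R,5S,8R)-8-(dec-9-en-1-yl)-3,4-dihydroxy-2,6-dioxo-1,7-dioxaspiro[4.4]nonane-4-carboxylate | C=CCCCCCCCC[C@@H]1C[C@@]2(OC(=O)[C@@H](O)[C@]2(O)C(=O)OC(C)(C)C)C(=O)O1
F6 | step 11 | tert-butyl (4S,5S,8R)-8-(dec-9-en-1-yl)-4-hydroxy-2,3,6-trioxo-1,7-dioxaspiro[4.4]nonane-4-carboxylate | C=CCCCCCCCC[C@@H]1C[C@@]2(OC(=O)C(=O)[C@]2(O)C(=O)OC(C)(C)C)C(=O)O1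
F7 | step 3 | 1-benzyl 2-tert-butyl 3-methyl 2-hydroxy-1-oxopropane-1,2,3-tricarboxylate (racemic) | O=C(OCc1ccccc1)C(=O)C(O)(CC(=O)OC)C(=O)OC(C)(C)C
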